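**Retrosynthetic overview**
The target is the linear pentamer F–CH2–P–CH2–P–CH2–P–CH2–F. F is a 2-butyryl-3,5-dihydroxy-4,4-dimethylcyclohexa-2,5-dien-1-one ring joined through C6, and P is a butyrylphloroglucinol ring joined through its two free ring carbons. The four CH2 bridges are cut in pairs from the outside in, which in the forward sense is two-directional growth from the central P ring by Mannich base/o-quinone methide couplings.
Each F ring is cut at C1–C2 and C3–C4. This gives a two-carbon piece, butyrylketene (stored in a dioxinone as a temporary ring), and a four-carbon piece, the 1,3-bis(silyloxy)diene of methyl isobutyrylacetate. Both bonds form in one flask by ketene C-acylation followed by Claisen closure, a formal [4+2].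
Enabling feature: around the F ring the oxygen-bearing carbons C1, C3 and C5 alternate with the enolate-type carbons C2, C4 and C6, so both cut bonds are acyl–enolate bonds that match a ketene C=C (C3 electrophilic first, C2 nucleophilic afterwards). The quaternary C4(CH3)2 forbids aromatisation, closes the aldol exit and speeds ring closure, while C6–H stays free for bridging.
Ring order: the two F rings are the only rings built, and one batch from step 4 serves both ends. The three P rings come from phloroglucinol.
Key step: step 4

Remark on the chemistry: the target has no stereocentre and no configurationally stable double bond (every ring C=C is an enol tautomer), so it is achiral and no enantioselective step is needed. All SMILES are written in one tautomer, and the geometry of the silyl enol ethers is erased later and is left open.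

Step 1
Reactants: 1 methyl 4-methyl-3-oxopentanoate (methyl isobutyrylacetate)
Product: 2 methyl 4-methyl-3-(trimethylsilyloxy)pent-2-enoate
Conditions: TMSCl, Et3N, hexane, rt; filter, concentrate
Reagents that add atoms: chlorotrimethylsilane, C[Si](C)(C)Cl
Why: O-silylation of the enolised β-keto ester under soft enolisation is the standard first stage in the preparation of 1,3-bis(silyloxy)dienes, and no stereocentre is formed.

Step 2
Reactants: 2 methyl 4-methyl-3-(trimethylsilyloxy)pent-2-enoate
Product: 3 1-methoxy-4-methyl-1,3-bis(trimethylsilyloxy)penta-1,3-diene
Conditions: LDA, THF, −78 °C; TMSCl, −78 → 0 °C; hexane, filter; used crude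
Reagents that add atoms: chlorotrimethylsilane, C[Si](C)(C)Cl
Why: Kinetic vinylogous (γ) deprotonation of the β-silyloxy enoate at the isopropyl methine, its only γ-hydrogen, followed by O-silylation of the extended ester enolate should give the bis(silyloxy)diene as in the standard preparation of this reagent class.

Step 3
Reactants: 4 2,2,6-trimethyl-4H-1,3-dioxin-4-one
Product: 5 2,2-dimethyl-6-propyl-4H-1,3-dioxin-4-one
Conditions: LDA, THF/DMPU, −78 °C; EtI, −78 → −20 °C
Reagents that add atoms: iodoethane, CCI
Why: Vinylogous enolate alkylation (γ-alkylation of the lithium dienolate of the dioxinone with a primary iodide) lengthens the 6-methyl to the 6-propyl group and stores butyrylketene in a neutral, aprotic temporary ring.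

Step 4
Reactants: 3 1-methoxy-4-methyl-1,3-bis(trimethylsilyloxy)penta-1,3-diene (1.5 equiv); 5 2,2-dimethyl-6-propyl-4H-1,3-dioxin-4-one
Product: 9 butyrylfilicinic acid (2-butyryl-3,5-dihydroxy-4,4-dimethylcyclohexa-2,5-dien-1-one), via butyrylketene 6 (not isolated), via bis-silyl acylation adduct 7 (not isolated), via triketo ester 8 (not isolated)
Conditions: 5 added slowly to 3, PhMe, 110 °C, acetone distilled off; then NaOMe (5 equiv), MeOH, 25 → 60 °C, same flask; 1 M HCl
Reagents that add atoms: none
Why: Proposed new method: at 110 °C dioxinone 5 loses acetone by retro-[4+2] and the butyrylketene 6 set free is attacked at its sp ketene carbon by the dimethyl-substituted terminus of diene 3, which makes the bond between the quaternary ring carbon C4 and C3, and silyl transfer from the ester oxocarbenium ion to the diketonate oxygen gives 7. Methoxide added to the same flask removes both silyl groups, and in the polyenolate of 8 the carbon between the two ketones (future C2) attacks the methyl ester (future C1) and expels methoxide, so that the C=C unit of the ketene has acted first as electrophile and then as nucleophile in a formal [4+2] annulation. The closest known reaction types are the C–C bond-forming hetero-Diels–Alder capture of dioxinone-derived acylketenes by enol ethers and ketene acetals, the terminal acylation of 1,3-bis(silyloxy)dienes by acid chlorides, and the strong-base Claisen cyclisation of 3,5,7-triketo esters to acylphloroglucinols; new is their merger with a carbocycle as outcome. The only ring closed is the six-membered carbocycle, by a 6-(enolexo)-exo-trig Claisen (Dieckmann-type) acylation, and no stereocentre is formed. Terminal rather than α-attack on the diene is needed and is secured by the convergence of all three oxygen donors on the terminal carbon, by the two OSiMe3 groups that flank the α-CH and by the small steric demand of a ketene carbon; any O-closed form of the first adduct holds the same C–C bond and is opened by methoxide to the same 8. Claisen rather than aldol closure or retro-Claisen cleavage is needed and is secured by excess strong base, which ties up all three ketones as enolates and leaves the ester as the only electrophile, by the gem-dimethyl carbon, which forbids aromatisation of an aldol product and speeds ring closure (gem-dialkyl effect), and by the irreversible formation of the vinylogous-acid anion of 9; slow addition of 5 to excess 3 with removal of acetone holds down ketene dimerisation.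

Step 5
Reactants: 10 phloroglucinol (benzene-1,3,5-triol)
Product: 11 1-(2,4,6-trihydroxyphenyl)butan-1-one (butyrylphloroglucinol)
Conditions: butyryl chloride, AlCl3, CH2Cl2/PhNO2, 0 → 45 °C; aq. HCl
Reagents that add atoms: butyryl chloride, CCCC(=O)Cl
Why: Friedel–Crafts C-acylation of phloroglucinol should stop after one acyl group because the chelated aryl ketone deactivates the ring.

Step 6
Reactants: 11 1-(2,4,6-trihydroxyphenyl)butan-1-one
Product: 13 1-[3,5-bis(dimethylaminomethyl)-2,4,6-trihydroxyphenyl]butan-1-one, via mono-Mannich base 12 (not isolated)
Conditions: CH2(NMe2)2 (2.5 equiv), 1,4-dioxane, 0 °C → rt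
Reagents that add atoms: N,N,N',N'-tetramethylmethanediamine, CN(C)CN(C)C
Why: In this Mannich reaction of an electron-rich phenol with a preformed aminal both free ring carbons are aminomethylated, and the excess of aminal at low temperature keeps a Mannich base from alkylating unreacted 11.

Step 7
Reactants: 13 1-[3,5-bis(dimethylaminomethyl)-2,4,6-trihydroxyphenyl]butan-1-one; 11 1-(2,4,6-trihydroxyphenyl)butan-1-one (10 equiv)
Product: 17 linear trimer (central butyrylphloroglucinol ring carrying a (3-butyryl-2,4,6-trihydroxyphenyl)methyl group on each of its two remaining ring carbons), via quinone methide 14 (not isolated), via half-coupled amine 15 (not isolated), via second quinone methide 16 (not isolated)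
Conditions: 1,4-dioxane, 90 °C, N2 sweep; excess 11 recovered
Reagents that add atoms: none
Why: Thermal loss of dimethylamine from each ortho-hydroxybenzylamine arm gives an o-quinone methide that is captured by a free ring carbon of 11 (Friedel–Crafts-type conjugate addition, the Mannich base route to methylenebisphloroglucinols), and the large excess of 11 keeps the free CH positions of the product from competing.

Step 8
Reactants: 17 linear trimer
Product: 19 trimer bis-Mannich base (17 with a dimethylaminomethyl group on the free CH of each terminal ring), via mono-Mannich base 18 (not isolated)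
Conditions: CH2(NMe2)2 (3 equiv), THF, 0 °C → rt
Reagents that add atoms: N,N,N',N'-tetramethylmethanediamine, CN(C)CN(C)C
Why: The same phenol Mannich reaction meets no choice of site here, since the two terminal rings of 17 hold the only two free aromatic CH positions, so the symmetric core is activated at both ends at once.

Step 9
Reactants: 19 trimer bis-Mannich base; 9 butyrylfilicinic acid (2.2 equiv)
Product: 23 CNP0188003.0 (pentamer butyrylfilicinic acid–CH2–[butyrylphloroglucinol–CH2]3–butyrylfilicinic acid), via terminal quinone methide 20 (not isolated), via half-capped amine 21 (not isolated), via second quinone methide 22 (not isolated)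
Conditions: THF, 55 °C, N2 sweep; 0.5 M HCl wash
Reagents that add atoms: none
Why: The strongly acidic vinylogous acid 9 protonates the benzylic amines of 19, which lose dimethylamine to o-quinone methides that are trapped at C6 of the filicinate anion (Michael-type C-alkylation of a cyclic β-triketone), and because 9 is the only C-nucleophile and 19 the only electrophile both ends should be capped alike without creating a stereocentre.

**Compound list**
1 | methyl 4-methyl-3-oxopentanoate | COC(=O)CC(=O)C(C)C | starting material
2 | methyl 4-methyl-3-(trimethylsilyloxy)pent-2-enoate | COC(=O)C=C(O[Si](C)(C)C)C(C)C | intermediate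
3 | 1-methoxy-4-methyl-1,3-bis(trimethylsilyloxy)penta-1,3-diene | COC(O[Si](C)(C)C)=CC(O[Si](C)(C)C)=C(C)C | intermediate
4 | 2,2,6-trimethyl-4H-1,3-dioxin-4-one | CC1=CC(=O)OC(C)(C)O1 | starting material
5 | 2,2-dimethyl-6-propyl-4H-1,3-dioxin-4-one | CCCC1=CC(=O)OC(C)(C)O1 | intermediate
6 | butyrylketene (3-oxohex-1-en-1-one) | CCCC(=O)C=C=O | intermediate
7 | methyl 4,4-dimethyl-5-oxo-3,7-bis(trimethylsilyloxy)deca-2,6-dienoate | CCCC(O[Si](C)(C)C)=CC(=O)C(C)(C)C(O[Si](C)(C)C)=CC(=O)OC | intermediate
8 | methyl 4,4-dimethyl-3,5,7-trioxodecanoate | CCCC(=O)CC(=O)C(C)(C)C(=O)CC(=O)OC | intermediate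
9 | butyrylfilicinic acid (2-butyryl-3,5-dihydroxy-4,4-dimethylcyclohexa-2,5-dien-1-one) | CCCC(=O)C1=C(O)C(C)(C)C(O)=CC1=O | intermediate
10 | phloroglucinol | Oc1cc(O)cc(O)c1 | starting material
11 | 1-(2,4,6-trihydroxyphenyl)butan-1-one | CCCC(=O)c1c(O)cc(O)cc1O | intermediate
12 | 1-[3-(dimethylaminomethyl)-2,4,6-trihydroxyphenyl]butan-1-one | CCCC(=O)c1c(O)cc(O)c(CN(C)C)c1O | intermediate
13 | 1-[3,5-bis(dimethylaminomethyl)-2,4,6-trihydroxyphenyl]butan-1-one | CCCC(=O)c1c(O)c(CN(C)C)c(O)c(CN(C)C)c1O | intermediate
14 | o-quinone methide from 13 (one arm eliminated) | CCCC(=O)C1=C(O)C(=C)C(=O)C(CN(C)C)=C1O | intermediate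
15 | half-coupled amine (methylene-bridged dimer still bearing one CH2NMe2) | CCCC(=O)c1c(O)cc(O)c(Cc2c(O)c(CN(C)C)c(O)c(C(=O)CCC)c2O)c1O | intermediate
16 | o-quinone methide from 15 | CCCC(=O)c1c(O)cc(O)c(CC2=C(O)C(C(=O)CCC)=C(O)C(=C)C2=O)c1O | intermediate
17 | linear trimer of butyrylphloroglucinol (two CH2 bridges) | CCCC(=O)c1c(O)cc(O)c(Cc2c(O)c(Cc3c(O)cc(O)c(C(=O)CCC)c3O)c(O)c(C(=O)CCC)c2O)c1O | intermediate
18 | trimer mono-Mannich base | CCCC(=O)c1c(O)c(CN(C)C)c(O)c(Cc2c(O)c(Cc3c(O)cc(O)c(C(=O)CCC)c3O)c(O)c(C(=O)CCC)c2O)c1O | intermediate
19 | trimer bis-Mannich base | CCCC(=O)c1c(O)c(CN(C)C)c(O)c(Cc2c(O)c(Cc3c(O)c(CN(C)C)c(O)c(C(=O)CCC)c3O)c(O)c(C(=O)CCC)c2O)c1O | intermediate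
20 | terminal o-quinone methide from 19 | CCCC(=O)C1=C(O)C(=C)C(=O)C(Cc2c(O)c(Cc3c(O)c(CN(C)C)c(O)c(C(=O)CCC)c3O)c(O)c(C(=O)CCC)c2O)=C1O | intermediate
21 | half-capped amine (tetramer bearing one CH2NMe2) | CCCC(=O)C1=C(O)C(C)(C)C(O)=C(Cc2c(O)c(Cc3c(O)c(Cc4c(O)c(CN(C)C)c(O)c(C(=O)CCC)c4O)c(O)c(C(=O)CCC)c3O)c(O)c(C(=O)CCC)c2O)C1=O | intermediate
22 | o-quinone methide from 21 | CCCC(=O)C1=C(O)C(C)(C)C(O)=C(Cc2c(O)c(Cc3c(O)c(CC4=C(O)C(C(=O)CCC)=C(O)C(=C)C4=O)c(O)c(C(=O)CCC)c3O)c(O)c(C(=O)CCC)c2O)C1=O | intermediate
23 | CNP0188003.0 (achiral pentamer) | CCCC(=O)C1=C(O)C(C)(C)C(O)=C(Cc2c(O)c(Cc3c(O)c(Cc4c(O)c(CC5=C(O)C(C)(C)C(O)=C(C(=O)CCC)C5=O)c(O)c(C(=O)CCC)c4O)c(O)c(C(=O)CCC)c3O)c(O)c(C(=O)CCC)c2O)C1=O | target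

**Step count:** 9 steps in total. The longest linear sequence is 5 steps (5, 6, 7, 8, 9). The branch through steps 1, 2, 4 and 9 has 4 steps, and step 3 feeds step 4.

**Steps most likely to fail**

Step 4 (new method). The ketene may be taken up at the unhindered α-carbon of the diene or may dimerise. The diene may lose its silyl groups before it is acylated. In the methoxide stage, aldol–dehydration or cleavage beside the quaternary carbon may compete with the Claisen closure. The fallback uses known chemistry and derives the ring from an arene instead of building it. It sets out from 11, which is treated with NaOMe and MeI in MeOH so that one free ring carbon is C-methylated twice (alkylative dearomatisation of an acylphloroglucinol), and it comes back to the route at 9. Under- and over-methylated material has to be separated. No compound outside the list is made (F0).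

Step 7. The free CH positions of the growing product may compete with 11 for the quinone methide, which would give chain growth beyond the trimer. The hot, amine-containing medium may also cause exchange of methylene bridges between rings. The fallback reverses the order of assembly (outside in) and avoids the trimer altogether. It sets out from 11, which in excess with one equivalent of the aminal gives the mono-Mannich base 12, this time isolated. Warming 12 with 9 gives norflavaspidic acid BB F1, which has a single free aromatic CH. Two equivalents or slightly more of F1 are then heated with 13, so that a strictly monofunctional nucleophile meets a bifunctional electrophile. The fallback comes back to the route at 23.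

Step 9. The temperature needed to eliminate the amine from 19 may already allow retro-Michael opening of the new filicinic–CH2–aryl bridges, with scrambling as the result. The second capping may stall, and cyclodehydration between a phenol and a neighbouring enol may set in. The fallback reverses the polarity of the coupling. It sets out from 9 and 17. Compound 9 is added to excess aminal at 0 °C to give 2-butyryl-6-(dimethylaminomethyl)-3,5-dihydroxy-4,4-dimethylcyclohexa-2,5-dien-1-one F2. This loses dimethylamine at or below room temperature to give 2-butyryl-3-hydroxy-4,4-dimethyl-6-methylenecyclohex-2-ene-1,5-dione F3. The much more reactive acceptor F3 is captured by the two free aromatic CH positions of 17 (conjugate addition of an acylphloroglucinol to an alkylidene β-triketone). The fallback comes back to the route at 23.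

**Further compounds**
F0 | step 4 | none | none
F1 | step 7 | norflavaspidic acid BB (2-butyryl-6-[(3-butyryl-2,4,6-trihydroxyphenyl)methyl]-3,5-dihydroxy-4,4-dimethylcyclohexa-2,5-dien-1-one) | CCCC(=O)C1=C(O)C(C)(C)C(O)=C(Cc2c(O)cc(O)c(C(=O)CCC)c2O)C1=O
F2 | step 9 | 2-butyryl-6-(dimethylaminomethyl)-3,5-dihydroxy-4,4-dimethylcyclohexa-2,5-dien-1-one | CCCC(=O)C1=C(O)C(C)(C)C(O)=C(CN(C)C)C1=O
F3 | step 9 | 2-butyryl-3-hydroxy-4,4-dimethyl-6-methylenecyclohex-2-ene-1,5-dione | CCCC(=O)C1=C(O)C(C)(C)C(=O)C(=C)C1=O
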